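## Structural features

The target is [(1R,2R,5R,6S)-2,5-bis(benzoyloxy)-1,6-dihydroxycyclohex-3-en-1-yl]methyl benzoate: a single carbocycle (ring A, a cyclohex-3-ene) whose four sp3 ring carbons all carry oxygen, plus one exocyclic carbon C7 on C1. C1 is a fully substituted carbinol (OH and CH2OBz), C2 and C5 are allylic benzoates on either side of the C3=C4 double bond, and C6 is a free secondary alcohol between C5 and C1. The stereocentres C5, C6, C1 and C2 are contiguous and their oxygens alternate faces (C5-O β, C6-O α, C1-O β, C2-O α). Every neighbouring pair of oxygens is therefore trans, and C7 is cis to both flanking oxygens. The fragile points are the benzoates next to free hydroxyls (acyl migration under base), the two allylic esters (ionisation, or loss of benzoic acid towards an arene) and the tertiary alcohol. The real difficulty is twofold: setting the quaternary C1 against two oxygenated neighbours, and leaving exactly C1-OH and C6-OH free among five oxygens. The key step uses two facts. The trans pair C5(β-OBz)/C6(α-OH) has the configuration of O3/O4 of D-glucose. Ring A with a carbonyl at C1 and a hydroxyl at C3 is a β-hydroxy ketone, so C2–C3 is an aldol bond; C1 and C2 then correspond to sugar C5 and C6, and C3 and C4 to sugar C1 and C2.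

## Logic of the disconnections

24 ⇒ 23. The O–Si bond on the C6 oxygen is cut last. C6-OH is the one secondary hydroxyl that must stay free beside three benzoates, so keeping it silylated to the end removes every acyl-migration pathway towards it. The forward step must use an acidic, non-basic fluoride source.

23 ⇒ 22 ⇒ 20. The C3=C4 π bond is traced back to the two C–O bonds of a cis-3,4-diol, through its cyclic thiocarbonate. This takes the allylic character away from both benzoates in all earlier intermediates and returns ring A to a fully oxygenated cyclohexane. The forward step needs a cis diol (syn elimination), near-neutral conditions, and a tertiary C1-OH that stays out of the reaction.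

20 ⇒ 19. The two hydroxyls destined to disappear are tied together as one aryl acetal. One unit masks both and is released by mild acid; the hydrolysis must spare the silyl ether and three esters.

19 ⇒ 18 ⇒ 17. The acyl C–O bond at C7 is cut, then the C1–O and C7–O bonds (retro-dihydroxylation), leaving an exocyclic C1=C7 alkene. In 17 the C3 oxygen is axial on the α-face and screens that face of C1, so an oxidant should come from the β-face and place C1-OH β, as required. A carbon nucleophile added directly to the ketone would be steered to the β-face for the same reason, which would put C7 on the wrong side; C7 is therefore introduced first as sp2 carbon. The forward steps need β-selective osmylation and benzoylation of the primary hydroxyl only.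

17 ⇒ 15 + 16. The C1=C7 bond is cut to a ketone and a one-carbon unit. The ketone has one benzoate α and another β, so the methylenation must be non-basic and must not touch esters.

15 ⇒ 14. The acetal C–O bond to the C3 oxygen is cut. The acetal is the oxidised form of the C4 benzyl-type ether closed onto the free C3 hydroxyl. This protects the aldol hydroxyl without base and without a new protecting reagent, and it blocks retro-aldol, dehydration and a C2→C3 benzoyl shift. It needs the C3 hydroxyl cis to the C4 oxygen and dry conditions.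

14 ⇒ 12. The C2–C3 bond is cut (aldol retron). The keto-aldehyde is masked as a pyranoside whose sugar C5=C6 enol benzoate already carries the C2 benzoate. Ring A is thereby reduced to a hexopyranoside, and C4, C5 and C6 come unchanged from sugar C2, C3 and C4. The forward step must unmask both carbonyls under conditions that let the enolate close the ring and place the C2 benzoate equatorial.

12 ⇒ 10 + 11. The enol O–acyl bond is cut to an aldehyde and an acyl donor. The forward step must give the Z enol ester and must not eliminate the silyloxy group β to the aldehyde.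

10 ⇒ 9 ⇒ 8 ⇒ 6 + 7. The oxidation level at sugar C6 is adjusted and two O–Si bonds are cut. Silylating both hydroxyls and freeing the primary one is the dependable way to leave silicon on sugar O4 only.

6 ⇒ 5 ⇒ 3 ⇒ 1 + 2 (and 4). The 4,6-acetal is restored, then the O3–acyl and O2–benzyl bonds are cut. The acetal of 1 leaves only O2 and O3 to tell apart, and 1 is a catalogue compound. The forward alkylation must select O2.

## Other disconnections considered

Alternative 1: The cut runs through C1–C6 and C2–C3, a [4+2] retron. Forward, furan A1 and 2-bromoacrolein A2 combine under a chiral B-butyl oxazaborolidine Lewis acid (N-tosyl-tryptophan derived) to give the oxanorbornene aldehyde A3.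
- In favour: one catalytic step from two achiral bulk chemicals builds ring A and sets the quaternary C1 with C7 attached (as the aldehyde) and bromine as placeholder for the tertiary oxygen. The bridging oxygen sits on C6 and C3, so an SN2′-type opening by a benzoate could reveal C6-OH, C5-OBz and the C3=C4 alkene together.
- Against: C2 arrives as a bare methylene and needs a late C–H oxidation beside the quaternary centre with face control. The C–Br to C–OH exchange at a hindered tertiary carbon must give one configuration. Furan cycloadditions are reversible and A2 is labile.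
- Comparison: for C1 and C7 this plan is better than the chosen one, which spends steps 10 to 12 and relies on a facial preference. For reaching the carbocycle it is also better (one step against eight to 14). For C2, C5 and C6 the chosen plan is stronger, because the enol benzoate of 12 delivers the C2 oxygen in the ring-forming step and the sugar supplies C5 and C6 without any selectivity question. Both ring closures pass through well-understood ordered transition states; the absolute configuration is catalyst-controlled here and chiral-pool-derived in the chosen plan, which is the safer of the two.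

Alternative 2: The cut is at the allylic C2–O and C5–O bonds of a preformed ring. Forward, racemic all-trans cyclohex-5-ene-1,2,3,4-tetrayl tetrakis(2,2,2-trichloroethyl carbonate) A4 (conduritol B tetracarbonate) is ionised by zerovalent palladium with a chiral bisphosphine. Both enantiomers give a common meso π-allyl, and a benzoate nucleophile attacks with one absolute sense, twice, to give the dibenzoate biscarbonate A5.
- In favour: C2, C5, C6, the alkene and both allylic benzoates arrive with absolute configuration in one stereoconvergent catalytic step that wastes neither enantiomer. A5 is C2-symmetric, so after the carbonates are removed the two hydroxyls are homotopic and a mono-oxidation has no regiochemical ambiguity.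
- Against: C1 is still a secondary carbinol. It must become a ketone that is β,γ-unsaturated and flanked by a benzoate, a type that readily loses benzoic acid and aromatises. C7 must then be added cis to both neighbouring oxygens while the ring alkene is present, which rules out a methylenation–dihydroxylation sequence.
- Comparison: for C2, C5, C6 and the alkene this plan is clearly better than the chosen one, which needs steps 13 to 15 for the alkene alone, and it is shorter up to the key intermediate. For C1 and C7 the chosen plan is stronger, because that chemistry is done on the saturated ketone 15 before any alkene exists. Mechanistically the palladium double inversion is as reliable on its substrate class as the aldol closure is on 12.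

Alternative 3: The cut is at the C5–O and C6–O bonds of an oxirane. Forward, the prochiral dienone 4-(benzoyloxymethyl)-4-(triethylsilyloxy)cyclohexa-2,5-dienone A6 undergoes asymmetric nucleophilic epoxidation of one enantiotopic enone alkene, anti to the silyloxy group, to give the epoxy enone A7.
- In favour: C1 with its CH2OBz arm is present from the start at the right oxidation level, A6 is a few steps from a simple para-substituted phenol, and one step creates three stereocentres.
- Against: the epoxidation must solve two selectivities at once (which alkene, which face) and must stop before the bis-epoxide. After A7 the oxygen pattern is off by a 1,3-shift: the carbonyl is at C4 and the alkene at C2=C3, while the target needs oxygen at C2 and the alkene at C3=C4. That calls for reduction, a stereospecific allylic ester transposition and a regioselective trans opening of the oxirane at C5 by benzoate.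
- Comparison: for C1 and C7 it equals Alternative 1 and betters the chosen plan, and on paper it is the shortest of all. For C5 and C6 it is comparable (trans opening gives what the sugar gives, but with a regiochemical question). For C2 it is weaker, since that oxygen arrives only by transposition. The desymmetrising epoxidation has less precedent on this substrate class than the carbocyclisation of 12.

Key step: step 8

Remarks on the chemistry (assumptions):
- Carbocycle locants follow the target (C1 ketone or quaternary carbon, C7 exocyclic carbon). With ring A drawn flat and C1→C6 clockwise, β is the upper face and α the lower.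
- The aldol hydroxyl of 14 is taken as axial (3α, cis to the C4 oxygen), the usual outcome of this cyclisation.
- The acetal carbon of 15, 17, 18 and 19 may be either epimer (aryl exo expected); it is removed in step 13 and is left undefined in the SMILES.

## Route

Step 1
Reactants: 1 methyl 4,6-O-[(R)-benzylidene]-α-D-glucopyranoside; 2 4-methoxybenzyl chloride
Product: 3 methyl 4,6-O-benzylidene-2-O-(4-methoxybenzyl)-α-D-glucopyranoside
Conditions: Bu2SnO, toluene, reflux (−H2O); then 2, Bu4NI (cat.), toluene, 90 °C
Reagents that add atoms: 4-methoxybenzyl chloride (2), COc1ccc(CCl)cc1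
Why: Stannylene-acetal-mediated regioselective O-alkylation; in the 2,3-O-dibutylstannylene acetal of an α-glucoside the oxygen at C2, next to the cis anomeric methoxy group, is the more nucleophilic, so the PMB group should go to O2 and leave O3 free.

Step 2
Reactants: 3 methyl 4,6-O-benzylidene-2-O-(4-methoxybenzyl)-α-D-glucopyranoside; 4 benzoyl chloride
Product: 5 methyl 3-O-benzoyl-4,6-O-benzylidene-2-O-(4-methoxybenzyl)-α-D-glucopyranoside
Conditions: BzCl, pyridine, DMAP (cat.), CH2Cl2, 0 °C to rt
Reagents that add atoms: benzoyl chloride (4), O=C(Cl)c1ccccc1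
Why: Nucleophile-catalysed acylation of the only free hydroxyl; this benzoate is the C5 benzoate of the target and is carried unchanged to the end.

Step 3
Reactants: 5 methyl 3-O-benzoyl-4,6-O-benzylidene-2-O-(4-methoxybenzyl)-α-D-glucopyranoside
Product: 6 methyl 3-O-benzoyl-2-O-(4-methoxybenzyl)-α-D-glucopyranoside
Conditions: AcOH/H2O 4:1, 60 °C
Reagents that add atoms: none
Why: Acid-catalysed acetal hydrolysis; aqueous acetic acid should cleave the benzylidene acetal while the PMB ether, the methyl glycoside and the benzoate (which migrates slowly under acid) remain.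

Step 4
Reactants: 6 methyl 3-O-benzoyl-2-O-(4-methoxybenzyl)-α-D-glucopyranoside; 7 tert-butyldimethylsilyl trifluoromethanesulfonate
Product: 8 methyl 3-O-benzoyl-4,6-bis-O-(tert-butyldimethylsilyl)-2-O-(4-methoxybenzyl)-α-D-glucopyranoside
Conditions: TBSOTf (2.5 equiv), 2,6-lutidine, CH2Cl2, 0 °C to rt
Reagents that add atoms: tert-butyldimethylsilyl trifluoromethanesulfonate (7), CC(C)(C)[Si](C)(C)OS(=O)(=O)C(F)(F)F
Why: Silylation with a silyl triflate and a hindered base; the triflate is reactive enough for the flanked O4, and the non-nucleophilic base should not trigger a 3→4 benzoyl shift.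

Step 5
Reactants: 8 methyl 3-O-benzoyl-4,6-bis-O-(tert-butyldimethylsilyl)-2-O-(4-methoxybenzyl)-α-D-glucopyranoside
Product: 9 methyl 3-O-benzoyl-4-O-(tert-butyldimethylsilyl)-2-O-(4-methoxybenzyl)-α-D-glucopyranoside
Conditions: HF·pyridine, pyridine, THF, 0 °C
Reagents that add atoms: none
Why: Selective desilylation; the primary silyl ether is far more accessible than the secondary one flanked by the benzoate and C5, so buffered HF·pyridine should free O6 only.

Step 6
Reactants: 9 methyl 3-O-benzoyl-4-O-(tert-butyldimethylsilyl)-2-O-(4-methoxybenzyl)-α-D-glucopyranoside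
Product: 10 methyl 3-O-benzoyl-4-O-(tert-butyldimethylsilyl)-2-O-(4-methoxybenzyl)-α-D-gluco-hexodialdo-1,5-pyranoside
Conditions: Dess–Martin periodinane, CH2Cl2, rt
Reagents that add atoms: none
Why: Dess–Martin oxidation of the primary alcohol; base-free conditions should avoid epimerisation at C5 and β-elimination of the O4 substituent, and the aldehyde is used directly.

Step 7
Reactants: 10 methyl 3-O-benzoyl-4-O-(tert-butyldimethylsilyl)-2-O-(4-methoxybenzyl)-α-D-gluco-hexodialdo-1,5-pyranoside; 11 benzoic anhydride
Product: 12 methyl (Z)-3,6-di-O-benzoyl-4-O-(tert-butyldimethylsilyl)-2-O-(4-methoxybenzyl)-α-D-xylo-hex-5-enopyranoside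
Conditions: Bz2O, K2CO3, MeCN, 80 °C
Reagents that add atoms: benzoic anhydride (11), O=C(OC(=O)c1ccccc1)c1ccccc1
Why: O-Acylation of the aldehyde enolate (enol ester formation); the enolate oxygen should sit syn to the ring oxygen rather than to C4 with its bulky silyloxy group (allylic strain, potassium bridging), which gives the Z enol benzoate, and a silyloxy group is too poor a leaving group for β-elimination to compete.

Step 8
Reactants: 12 methyl (Z)-3,6-di-O-benzoyl-4-O-(tert-butyldimethylsilyl)-2-O-(4-methoxybenzyl)-α-D-xylo-hex-5-enopyranoside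
Product: 14 (2R,3R,4S,5R,6S)-2,5-bis(benzoyloxy)-6-(tert-butyldimethylsilyloxy)-3-hydroxy-4-(4-methoxybenzyloxy)cyclohexanone (2α-OBz, 3α-OH, 4α-OPMB, 5β-OBz, 6α-OTBS), via open-chain mercurio keto-aldehyde 13 (not isolated)
Conditions: Hg(OCOCF3)2 (10 mol%), acetone/H2O 3:1, rt
Reagents that add atoms: water, O
Why: Ferrier carbocyclisation (hydroxymercuration, ring opening, intramolecular aldol) of a 6-O-acyl hex-5-enopyranoside; the closest known reaction type is the same cyclisation of the corresponding enol acetates. Divalent mercury adds to sugar C6 and water to C5, where the cation is stabilised by the ring oxygen; the hemiketal collapses, methanol leaves the anomeric carbon, and the α-mercurio ketone 13 (ketone at sugar C5, aldehyde at sugar C1) results. Its mercury enolate attacks the aldehyde and forms the C2–C3 bond; both enolate carbons lie inside the new ring, so the closure of ring A is 6-(enolendo)-exo-trig, a favoured mode. The transition state should be a chair in which the three sugar-derived substituents (C4-OPMB, C5-OBz, C6-OTBS) stay equatorial. At C2 the benzoate on the enolate carbon lies syn to the enolate oxygen (the arrangement matching the Z enol ester) and so ends equatorial (α); because C2 is α to the ketone, an axial epimer can drain to the same isomer under the weakly acidic conditions. At C3 the aldehyde oxygen is expected to be axial (α, trans to the C5 benzoate and cis to the C4 oxygen); this centre is erased later, but its cis relation to O4 is used in step 9. The step needs regioselective mercuration (secured by the oxocarbenium at sugar C5), reaction at the enol double bond rather than at the PMB arene (soft, catalytic mercury salt), and survival of the β-hydroxy ketone (aqueous acetone at room temperature, no base).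

Step 9
Reactants: 14 (2R,3R,4S,5R,6S)-2,5-bis(benzoyloxy)-6-(tert-butyldimethylsilyloxy)-3-hydroxy-4-(4-methoxybenzyloxy)cyclohexanone
Product: 15 (2α,3α,4α,5β,6α)-2,5-bis(benzoyloxy)-6-(tert-butyldimethylsilyloxy)-3,4-O-(4-methoxybenzylidene)-3,4-dihydroxycyclohexanone
Conditions: DDQ, 4 Å MS, CH2Cl2 (dry), 0 °C to rt
Reagents that add atoms: none
Why: DDQ-mediated oxidative cyclisation of a PMB ether onto a neighbouring hydroxyl; hydride abstraction gives the aryl oxocarbenium at O4, which the cis C3 hydroxyl traps to close a cis-fused dioxolane. The aldol hydroxyl is thus protected without base, so dehydration, retro-aldol and a C2→C3 benzoyl shift should not occur.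

Step 10
Reactants: 15 (2α,3α,4α,5β,6α)-2,5-bis(benzoyloxy)-6-(tert-butyldimethylsilyloxy)-3,4-O-(4-methoxybenzylidene)-3,4-dihydroxycyclohexanone; 16 dibromomethane
Product: 17 (2α,3α,4α,5β,6α)-2,5-bis(benzoyloxy)-6-(tert-butyldimethylsilyloxy)-3,4-O-(4-methoxybenzylidene)-1-methylenecyclohexane-3,4-diol
Conditions: Zn, CH2Br2, TiCl4, THF, −40 to 5 °C (reagent aged); then 15, CH2Cl2, 0 °C to rt
Reagents that add atoms: dibromomethane (16), BrCBr
Why: Lombardo methylenation; the zinc/titanium gem-dimetallic reagent is non-basic and selective for ketones over esters, so the α-benzoate should not epimerise, the β-benzoate should not eliminate, and the three esters should not be methylenated.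

Step 11
Reactants: 17 (2α,3α,4α,5β,6α)-2,5-bis(benzoyloxy)-6-(tert-butyldimethylsilyloxy)-3,4-O-(4-methoxybenzylidene)-1-methylenecyclohexane-3,4-diol
Product: 18 (1β-OH,2α,3α,4α,5β,6α)-2,5-bis(benzoyloxy)-6-(tert-butyldimethylsilyloxy)-1-(hydroxymethyl)-3,4-O-(4-methoxybenzylidene)cyclohexane-1,3,4-triol
Conditions: OsO4 (5 mol%), N-methylmorpholine N-oxide, acetone/H2O, rt
Reagents that add atoms: N-methylmorpholine N-oxide, C[N+]1([O-])CCOCC1; water, O
Why: Catalytic osmium tetroxide dihydroxylation (Upjohn conditions); in the chair of 17 the C3 acetal oxygen is axial on the α-face, 1,3 to C1, so the bulky oxidant should add from the β-face and give C1-OH β (equatorial) with C7 α, the configuration of the target. The same bias is seen in branched-chain sugars carrying an axial substituent β to an exocyclic alkene.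

Step 12
Reactants: 18 (1β-OH,2α,3α,4α,5β,6α)-2,5-bis(benzoyloxy)-6-(tert-butyldimethylsilyloxy)-1-(hydroxymethyl)-3,4-O-(4-methoxybenzylidene)cyclohexane-1,3,4-triol; 4 benzoyl chloride
Product: 19 (1β-OH,2α,3α,4α,5β,6α)-2,5-bis(benzoyloxy)-1-(benzoyloxymethyl)-6-(tert-butyldimethylsilyloxy)-3,4-O-(4-methoxybenzylidene)cyclohexane-1,3,4-triol
Conditions: BzCl, pyridine, CH2Cl2, 0 °C
Reagents that add atoms: benzoyl chloride (4), O=C(Cl)c1ccccc1
Why: Selective acylation of a primary alcohol beside a tertiary one, which does not react under these conditions. The step is also self-correcting: if the C2 benzoate had shifted to the C7 hydroxyl, benzoylation of the freed C2-OH would give the same 19.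

Step 13
Reactants: 19 (1β-OH,2α,3α,4α,5β,6α)-2,5-bis(benzoyloxy)-1-(benzoyloxymethyl)-6-(tert-butyldimethylsilyloxy)-3,4-O-(4-methoxybenzylidene)cyclohexane-1,3,4-triol
Product: 20 (1β-OH,2α,3α-OH,4α-OH,5β,6α)-2,5-bis(benzoyloxy)-1-(benzoyloxymethyl)-6-(tert-butyldimethylsilyloxy)cyclohexane-1,3,4-triol
Conditions: AcOH/H2O 4:1, rt to 40 °C
Reagents that add atoms: none
Why: Acid-catalysed hydrolysis of an electron-rich aryl acetal, which is much faster than loss of the hindered secondary silyl ether; acid also keeps benzoyl migration slow.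

Step 14
Reactants: 20 (1β-OH,2α,3α-OH,4α-OH,5β,6α)-2,5-bis(benzoyloxy)-1-(benzoyloxymethyl)-6-(tert-butyldimethylsilyloxy)cyclohexane-1,3,4-triol; 21 1,1'-thiocarbonyldiimidazole
Product: 22 (1β-OH,2α,3α,4α,5β,6α)-2,5-bis(benzoyloxy)-1-(benzoyloxymethyl)-6-(tert-butyldimethylsilyloxy)cyclohexane-1,3,4-triol 3,4-cyclic thiocarbonate
Conditions: 1,1'-thiocarbonyldiimidazole, DMAP (cat.), THF, 50 °C
Reagents that add atoms: 1,1'-thiocarbonyldiimidazole (21), S=C(n1ccnc1)n1ccnc1
Why: Cyclic thiocarbonate formation, the first half of the Corey–Winter olefination; only the cis C3,C4 diol can close the five-membered ring, and the tertiary C1 hydroxyl is too hindered to be thioacylated.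

Step 15
Reactants: 22 (1β-OH,2α,3α,4α,5β,6α)-2,5-bis(benzoyloxy)-1-(benzoyloxymethyl)-6-(tert-butyldimethylsilyloxy)cyclohexane-1,3,4-triol 3,4-cyclic thiocarbonate
Product: 23 [(1S,2R,5R,6S)-2,5-bis(benzoyloxy)-6-(tert-butyldimethylsilyloxy)-1-hydroxycyclohex-3-en-1-yl]methyl benzoate
Conditions: 1,3-dimethyl-2-phenyl-1,3,2-diazaphospholidine, THF, 40 °C
Reagents that add atoms: none
Why: Corey–Winter olefination in its low-temperature diazaphospholidine variant; desulfurisation gives the dioxolanylidene, which loses CO2 in a syn cycloreversion to the C3=C4 alkene. The mild, neutral conditions should leave the new allylic benzoates and the tertiary alcohol untouched.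

Step 16
Reactants: 23 [(1S,2R,5R,6S)-2,5-bis(benzoyloxy)-6-(tert-butyldimethylsilyloxy)-1-hydroxycyclohex-3-en-1-yl]methyl benzoate
Product: 24 [(1R,2R,5R,6S)-2,5-bis(benzoyloxy)-1,6-dihydroxycyclohex-3-en-1-yl]methyl benzoate
Conditions: HF·pyridine, THF, 0 °C to rt
Reagents that add atoms: none
Why: Fluoride-mediated desilylation under acidic conditions; no alkoxide is formed, so the C5 and C7 benzoates should not move to the freed C6 hydroxyl and the allylic esters should stay in place.

## Compound list

1 | methyl 4,6-O-[(R)-benzylidene]-α-D-glucopyranoside | CO[C@@H]1[C@H](O)[C@@H](O)[C@@H]2O[C@H](c3ccccc3)OC[C@H]2O1 | starting material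
2 | 4-methoxybenzyl chloride | COc1ccc(CCl)cc1 | starting material
3 | methyl 4,6-O-benzylidene-2-O-(4-methoxybenzyl)-α-D-glucopyranoside | CO[C@@H]1[C@H](OCc2ccc(OC)cc2)[C@@H](O)[C@@H]2O[C@H](c3ccccc3)OC[C@H]2O1 | intermediate
4 | benzoyl chloride | O=C(Cl)c1ccccc1 | starting material
5 | methyl 3-O-benzoyl-4,6-O-benzylidene-2-O-(4-methoxybenzyl)-α-D-glucopyranoside | CO[C@@H]1[C@H](OCc2ccc(OC)cc2)[C@@H](OC(=O)c2ccccc2)[C@@H]2O[C@H](c3ccccc3)OC[C@H]2O1 | intermediate
6 | methyl 3-O-benzoyl-2-O-(4-methoxybenzyl)-α-D-glucopyranoside | CO[C@@H]1[C@H](OCc2ccc(OC)cc2)[C@@H](OC(=O)c2ccccc2)[C@H](O)[C@@H](CO)O1 | intermediate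
7 | tert-butyldimethylsilyl trifluoromethanesulfonate | CC(C)(C)[Si](C)(C)OS(=O)(=O)C(F)(F)F | starting material
8 | methyl 3-O-benzoyl-4,6-bis-O-(tert-butyldimethylsilyl)-2-O-(4-methoxybenzyl)-α-D-glucopyranoside | CO[C@@H]1[C@H](OCc2ccc(OC)cc2)[C@@H](OC(=O)c2ccccc2)[C@H](O[Si](C)(C)C(C)(C)C)[C@@H](CO[Si](C)(C)C(C)(C)C)O1 | intermediate
9 | methyl 3-O-benzoyl-4-O-(tert-butyldimethylsilyl)-2-O-(4-methoxybenzyl)-α-D-glucopyranoside | CO[C@@H]1[C@H](OCc2ccc(OC)cc2)[C@@H](OC(=O)c2ccccc2)[C@H](O[Si](C)(C)C(C)(C)C)[C@@H](CO)O1 | intermediate
10 | methyl 3-O-benzoyl-4-O-(tert-butyldimethylsilyl)-2-O-(4-methoxybenzyl)-α-D-gluco-hexodialdo-1,5-pyranoside | CO[C@@H]1[C@H](OCc2ccc(OC)cc2)[C@@H](OC(=O)c2ccccc2)[C@H](O[Si](C)(C)C(C)(C)C)[C@@H](C=O)O1 | intermediate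
11 | benzoic anhydride | O=C(OC(=O)c1ccccc1)c1ccccc1 | starting material
12 | methyl (Z)-3,6-di-O-benzoyl-4-O-(tert-butyldimethylsilyl)-2-O-(4-methoxybenzyl)-α-D-xylo-hex-5-enopyranoside | CO[C@@H]1[C@H](OCc2ccc(OC)cc2)[C@@H](OC(=O)c2ccccc2)[C@H](O[Si](C)(C)C(C)(C)C)/C(=C/OC(=O)c2ccccc2)O1 | intermediate
13 | 3,6-di-O-benzoyl-4-O-(tert-butyldimethylsilyl)-2-O-(4-methoxybenzyl)-6-(trifluoroacetoxymercurio)-D-xylo-hexos-5-ulose, open chain, both C6 epimers | O=C[C@H](OCc1ccc(OC)cc1)[C@@H](OC(=O)c1ccccc1)[C@H](O[Si](C)(C)C(C)(C)C)C(=O)C(OC(=O)c1ccccc1)[Hg]OC(=O)C(F)(F)F | intermediate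
14 | (2R,3R,4S,5R,6S)-2,5-bis(benzoyloxy)-6-(tert-butyldimethylsilyloxy)-3-hydroxy-4-(4-methoxybenzyloxy)cyclohexanone | O=C1[C@H](OC(=O)c2ccccc2)[C@H](O)[C@H](OCc2ccc(OC)cc2)[C@@H](OC(=O)c2ccccc2)[C@@H]1O[Si](C)(C)C(C)(C)C | intermediate
15 | (2α,3α,4α,5β,6α)-2,5-bis(benzoyloxy)-6-(tert-butyldimethylsilyloxy)-3,4-O-(4-methoxybenzylidene)-3,4-dihydroxycyclohexanone | O=C1[C@H](OC(=O)c2ccccc2)[C@@H]2OC(c3ccc(OC)cc3)O[C@@H]2[C@@H](OC(=O)c2ccccc2)[C@@H]1O[Si](C)(C)C(C)(C)C | intermediate
16 | dibromomethane | BrCBr | starting material
17 | (2α,3α,4α,5β,6α)-2,5-bis(benzoyloxy)-6-(tert-butyldimethylsilyloxy)-3,4-O-(4-methoxybenzylidene)-1-methylenecyclohexane-3,4-diol | C=C1[C@H](OC(=O)c2ccccc2)[C@@H]2OC(c3ccc(OC)cc3)O[C@@H]2[C@@H](OC(=O)c2ccccc2)[C@@H]1O[Si](C)(C)C(C)(C)C | intermediate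
18 | (1β-OH,2α,3α,4α,5β,6α)-2,5-bis(benzoyloxy)-6-(tert-butyldimethylsilyloxy)-1-(hydroxymethyl)-3,4-O-(4-methoxybenzylidene)cyclohexane-1,3,4-triol | OC[C@]1(O)[C@H](OC(=O)c2ccccc2)[C@@H]2OC(c3ccc(OC)cc3)O[C@@H]2[C@@H](OC(=O)c2ccccc2)[C@@H]1O[Si](C)(C)C(C)(C)C | intermediate
19 | (1β-OH,2α,3α,4α,5β,6α)-2,5-bis(benzoyloxy)-1-(benzoyloxymethyl)-6-(tert-butyldimethylsilyloxy)-3,4-O-(4-methoxybenzylidene)cyclohexane-1,3,4-triol | O=C(OC[C@]1(O)[C@H](OC(=O)c2ccccc2)[C@@H]2OC(c3ccc(OC)cc3)O[C@@H]2[C@@H](OC(=O)c2ccccc2)[C@@H]1O[Si](C)(C)C(C)(C)C)c1ccccc1 | intermediate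
20 | (1β-OH,2α,3α-OH,4α-OH,5β,6α)-2,5-bis(benzoyloxy)-1-(benzoyloxymethyl)-6-(tert-butyldimethylsilyloxy)cyclohexane-1,3,4-triol | O=C(OC[C@]1(O)[C@H](OC(=O)c2ccccc2)[C@H](O)[C@H](O)[C@@H](OC(=O)c2ccccc2)[C@@H]1O[Si](C)(C)C(C)(C)C)c1ccccc1 | intermediate
21 | 1,1'-thiocarbonyldiimidazole | S=C(n1ccnc1)n1ccnc1 | starting material
22 | (1β-OH,2α,3α,4α,5β,6α)-2,5-bis(benzoyloxy)-1-(benzoyloxymethyl)-6-(tert-butyldimethylsilyloxy)cyclohexane-1,3,4-triol 3,4-cyclic thiocarbonate | O=C(OC[C@]1(O)[C@H](OC(=O)c2ccccc2)[C@@H]2OC(=S)O[C@@H]2[C@@H](OC(=O)c2ccccc2)[C@@H]1O[Si](C)(C)C(C)(C)C)c1ccccc1 | intermediate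
23 | [(1S,2R,5R,6S)-2,5-bis(benzoyloxy)-6-(tert-butyldimethylsilyloxy)-1-hydroxycyclohex-3-en-1-yl]methyl benzoate | O=C(OC[C@]1(O)[C@H](OC(=O)c2ccccc2)C=C[C@@H](OC(=O)c2ccccc2)[C@@H]1O[Si](C)(C)C(C)(C)C)c1ccccc1 | intermediate
24 | [(1R,2R,5R,6S)-2,5-bis(benzoyloxy)-1,6-dihydroxycyclohex-3-en-1-yl]methyl benzoate | O=C(OC[C@]1(O)[C@H](OC(=O)c2ccccc2)C=C[C@@H](OC(=O)c2ccccc2)[C@@H]1O)c1ccccc1 | target

## Step count and least certain steps

Total step count: 16. Longest linear sequence: 16 (the route is fully linear from 1).

Step 8 (key step). The likely failures are slow or incomplete hydroxymercuration of the hindered, acyl-substituted enol double bond, dehydration of the β-hydroxy ketone to an enone, and incomplete convergence at C2. Steps 7 and 8 stand or fall together, so one fallback covers both: the enol ester is given up and the C2 oxygen is added after the ring is closed. It sets out from 9. Iodination of the primary alcohol (I2, PPh3, imidazole, toluene) should give methyl 3-O-benzoyl-6-deoxy-6-iodo-4-O-(tert-butyldimethylsilyl)-2-O-(4-methoxybenzyl)-α-D-glucopyranoside F1. Elimination with AgF in pyridine should give the 6-deoxy enol ether methyl 3-O-benzoyl-6-deoxy-4-O-(tert-butyldimethylsilyl)-2-O-(4-methoxybenzyl)-α-D-xylo-hex-5-enopyranoside F2. Its carbocyclisation with Hg(OCOCF3)2 in aqueous acetone is the most widely used form of this reaction and should give the 2-deoxy ketone (3α,4α,5β,6α)-5-(benzoyloxy)-6-(tert-butyldimethylsilyloxy)-3-hydroxy-4-(4-methoxybenzyloxy)cyclohexanone F3. Oxidative acetal closure as in step 9 should give (3α,4α,5β,6α)-5-(benzoyloxy)-6-(tert-butyldimethylsilyloxy)-3,4-O-(4-methoxybenzylidene)-3,4-dihydroxycyclohexanone F4. α-Benzoyloxylation at the C2 methylene with N-methyl-O-benzoylhydroxylamine hydrochloride in DMSO, followed by equilibration to the equatorial ester, brings the route back at 15.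

Step 9. The likely failure is plain hydrolytic loss of the PMB group by adventitious water instead of ring closure. The fallback accepts this. From 14, DDQ in wet CH2Cl2 should give the cis-diol (2α,3α,4α,5β,6α)-2,5-bis(benzoyloxy)-6-(tert-butyldimethylsilyloxy)-3,4-dihydroxycyclohexanone F5. Acid-catalysed acetal exchange with 4-methoxybenzaldehyde dimethyl acetal (pyridinium p-toluenesulfonate, CH2Cl2) then returns to the route at 15.

Step 10. The likely failures are reductive loss of the α-benzoyloxy group by zinc, Lewis-acid opening of the aryl acetal, and a sluggish reaction at the doubly flanked carbonyl. The fallback is a two-stage Peterson olefination from 15. Me3SiCH2MgCl with CeCl3 (THF, −78 °C) is non-basic and selective for ketones; it should add from the open β-face to give the β-hydroxysilane (1α-OH,2α,3α,4α,5β,6α)-2,5-bis(benzoyloxy)-6-(tert-butyldimethylsilyloxy)-3,4-O-(4-methoxybenzylidene)-1-(trimethylsilylmethyl)cyclohexane-1,3,4-triol F6. The configuration at C1 does not matter, since acid-promoted elimination (BF3·OEt2, CH2Cl2, low temperature) gives the alkene and returns to the route at 17.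

Step 11. The likely failure is poor facial selectivity of the osmylation, since the β-face delivery creates a 1,3-diaxial contact between C7 and the C3 oxygen. If the α-face proves to be the open one, the same bias can be used with a carbon nucleophile. From 15, diazomethane (Et2O/MeOH, 0 °C, non-basic) should transfer methylene to the α-face of the ketone and give the spiro-epoxide (1β-O,2α,3α,4α,5β,6α)-2,5-bis(benzoyloxy)-6-(tert-butyldimethylsilyloxy)-3,4-O-(4-methoxybenzylidene)-1-oxaspiro[2.5]octane-5,6-diol-type oxirane F7 (oxirane oxygen β, CH2 α). Opening at the primary carbon with tetrabutylammonium benzoate and benzoic acid (toluene, 80 °C) then returns to the route at 19 and saves one step.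

Step 14. The likely failures are migration of the C2 benzoate to the cis C3 hydroxyl of 20 under the basic thioacylation conditions, and a thiocarbonyl imidazolide that does not close. The fallback avoids a cyclic derivative: from 20, direct deoxygenation of the vicinal diol with I2, PPh3 and imidazole in toluene at 80 to 100 °C (Garegg–Samuelsson olefination, which works for cis and trans diols and so also covers a wrong C3 configuration) should give 23, where the route resumes.

## Further compounds

F1 | step 8 | methyl 3-O-benzoyl-6-deoxy-6-iodo-4-O-(tert-butyldimethylsilyl)-2-O-(4-methoxybenzyl)-α-D-glucopyranoside | CO[C@@H]1[C@H](OCc2ccc(OC)cc2)[C@@H](OC(=O)c2ccccc2)[C@H](O[Si](C)(C)C(C)(C)C)[C@@H](CI)O1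
F2 | step 8 | methyl 3-O-benzoyl-6-deoxy-4-O-(tert-butyldimethylsilyl)-2-O-(4-methoxybenzyl)-α-D-xylo-hex-5-enopyranoside | CO[C@@H]1[C@H](OCc2ccc(OC)cc2)[C@@H](OC(=O)c2ccccc2)[C@H](O[Si](C)(C)C(C)(C)C)C(=C)O1
F3 | step 8 | (3α,4α,5β,6α)-5-(benzoyloxy)-6-(tert-butyldimethylsilyloxy)-3-hydroxy-4-(4-methoxybenzyloxy)cyclohexanone | O=C1C[C@H](O)[C@H](OCc2ccc(OC)cc2)[C@@H](OC(=O)c2ccccc2)[C@@H]1O[Si](C)(C)C(C)(C)C
F4 | step 8 | (3α,4α,5β,6α)-5-(benzoyloxy)-6-(tert-butyldimethylsilyloxy)-3,4-O-(4-methoxybenzylidene)-3,4-dihydroxycyclohexanone | O=C1C[C@@H]2OC(c3ccc(OC)cc3)O[C@@H]2[C@@H](OC(=O)c2ccccc2)[C@@H]1O[Si](C)(C)C(C)(C)C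
F5 | step 9 | (2α,3α,4α,5β,6α)-2,5-bis(benzoyloxy)-6-(tert-butyldimethylsilyloxy)-3,4-dihydroxycyclohexanone | O=C1[C@H](OC(=O)c2ccccc2)[C@H](O)[C@H](O)[C@@H](OC(=O)c2ccccc2)[C@@H]1O[Si](C)(C)C(C)(C)C
F6 | step 10 | (1α-OH,2α,3α,4α,5β,6α)-2,5-bis(benzoyloxy)-6-(tert-butyldimethylsilyloxy)-3,4-O-(4-methoxybenzylidene)-1-(trimethylsilylmethyl)cyclohexane-1,3,4-triol | C[Si](C)(C)C[C@@]1(O)[C@H](OC(=O)c2ccccc2)[C@@H]2OC(c3ccc(OC)cc3)O[C@@H]2[C@@H](OC(=O)c2ccccc2)[C@@H]1O[Si](C)(C)C(C)(C)C
F7 | step 11 | spiro-epoxide of 15 at C1 (oxirane oxygen β, CH2 α), with 2α-OBz, 3α,4α-O-(4-methoxybenzylidene), 5β-OBz, 6α-OTBS | C1O[C@]12[C@H](OC(=O)c3ccccc3)[C@@H]3OC(c4ccc(OC)cc4)O[C@@H]3[C@@H](OC(=O)c3ccccc3)[C@@H]2O[Si](C)(C)C(C)(C)C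
F0 | step 14 | none | none
A1 | alternative 1 | furan | c1ccoc1
A2 | alternative 1 | 2-bromoacrolein | C=C(Br)C=O
A3 | alternative 1 | 2-endo-bromo-7-oxabicyclo[2.2.1]hept-5-ene-2-exo-carbaldehyde | O=C[C@]1(Br)C[C@H]2C=C[C@@H]1O2
A4 | alternative 2 | racemic all-trans cyclohex-5-ene-1,2,3,4-tetrayl tetrakis(2,2,2-trichloroethyl carbonate), one enantiomer drawn | O=C(OCC(Cl)(Cl)Cl)O[C@H]1[C@H](OC(=O)OCC(Cl)(Cl)Cl)C=C[C@@H](OC(=O)OCC(Cl)(Cl)Cl)[C@@H]1OC(=O)OCC(Cl)(Cl)Cl
A5 | alternative 2 | conduritol B 2,5-dibenzoate 1,6-bis(2,2,2-trichloroethyl carbonate), single enantiomer | O=C(OCC(Cl)(Cl)Cl)O[C@H]1[C@H](OC(=O)c2ccccc2)C=C[C@@H](OC(=O)c2ccccc2)[C@@H]1OC(=O)OCC(Cl)(Cl)Cl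
A6 | alternative 3 | 4-(benzoyloxymethyl)-4-(triethylsilyloxy)cyclohexa-2,5-dienone | O=C(OCC1(O[Si](CC)(CC)CC)C=CC(=O)C=C1)c1ccccc1
A7 | alternative 3 | 5,6-epoxy-4-oxo-1-(triethylsilyloxy)cyclohex-2-enylmethyl benzoate | O=C(OC[C@]1(O[Si](CC)(CC)CC)C=CC(=O)[C@@H]2O[C@H]12)c1ccccc1
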